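The route rests on cutting the C3–C4 bond of the dihydropyranone ring C. The feature exploited is the α-ketol there: the tertiary carbinol C3, carrying ring B, sits next to the C4 ketone on ring A, which is the retron of a crossed benzoin. A chiral triazolylidene converts the aldehyde of an aryloxy ketone (a ring A salicylaldehyde etherified with a ring B phenacyl unit) into an acyl anion equivalent that attacks the ketone, closing ring C and setting C3 with its hydroxyl in one operation. The prenyl ether masking O5 in that precursor is then relayed to C8 by a Claisen–Cope shift.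

Key step: step 8

Remark on the chemistry: the (S) configuration at C3 requires bond formation on the Re face of the ketone. The sense of induction of the triazolium salt named in step 8 is assumed by analogy; its antipode is equally available if a model cyclization shows the opposite sense. tert-Butyl 2-methylbut-3-en-2-yl carbonate is treated as a purchasable reagent. "Prenyl" means 3-methylbut-2-en-1-yl throughout.

Step 1
Reactants: 1 2,4,6-trihydroxybenzaldehyde
Product: 2 2,6-dihydroxy-4-methoxybenzaldehyde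
Conditions: MeI (1.0 equiv), K2CO3 (1.0 equiv), acetone, 0 °C to rt
Reagents that add atoms: iodomethane, CI
Why: Williamson etherification, in which the 4-OH (para to the formyl group, not hydrogen-bonded, most acidic) should react first as its phenoxide while the two ortho hydroxyls are held back by chelation to the aldehyde.

Step 2
Reactants: 2 2,6-dihydroxy-4-methoxybenzaldehyde
Product: 3 2-hydroxy-4-methoxy-6-[(3-methylbut-2-en-1-yl)oxy]benzaldehyde
Conditions: prenyl bromide (1.05 equiv), K2CO3 (1.1 equiv), acetone, rt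
Reagents that add atoms: prenyl bromide (1-bromo-3-methylbut-2-ene), CC(C)=CCBr
Why: Williamson mono-etherification of a symmetric diol, so regiochemistry is not an issue, and after the first alkylation the remaining hydroxyl is locked in a hydrogen bond to the formyl oxygen and should react much more slowly.

Step 3
Reactants: 4 1-(2,4-dihydroxyphenyl)ethanone (2,4-dihydroxyacetophenone)
Product: 5 1-{2-hydroxy-4-[(2-methylbut-3-en-2-yl)oxy]phenyl}ethanone
Conditions: tert-butyl 2-methylbut-3-en-2-yl carbonate (1.2 equiv), Pd(PPh3)4 (2 mol%), THF, 0 °C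
Reagents that add atoms: tert-butyl 2-methylbut-3-en-2-yl carbonate, C=CC(C)(C)OC(=O)OC(C)(C)C
Why: Tsuji–Trost O-allylation with zerovalent palladium, in which the free 4-phenoxide should attack the 1,1-dimethyl-π-allyl complex at its substituted terminus under kinetic control at low temperature, while the chelated 2-OH stays untouched.

Step 4
Reactants: 5 1-{2-hydroxy-4-[(2-methylbut-3-en-2-yl)oxy]phenyl}ethanone
Product: 6 1-[2,4-dihydroxy-3-(3-methylbut-2-en-1-yl)phenyl]ethanone
Conditions: N,N-diethylaniline, 140 °C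
Reagents that add atoms: none
Why: aromatic Claisen rearrangement ([3,3]), which transposes the allyl unit into a prenyl group; the hydrogen-bonded chelate of the 2-OH and the acetyl group (bond fixation) should direct it to C3 between the two oxygens and not to C5.

Step 5
Reactants: 6 1-[2,4-dihydroxy-3-(3-methylbut-2-en-1-yl)phenyl]ethanone
Product: 8 1-[2-methoxy-3-(3-methylbut-2-en-1-yl)-4-(prop-2-en-1-yloxy)phenyl]ethanone, via allyl ether 7 (not isolated)
Conditions: allyl bromide (1.0 equiv), K2CO3, DMF, rt; then MeI (3 equiv), 50 °C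
Reagents that add atoms: allyl bromide, C=CCBr; iodomethane, CI
Why: two Williamson etherifications in one flask, the unchelated 4-OH being alkylated at room temperature and the chelated, flanked 2-OH only with excess MeI and heat.

Step 6
Reactants: 8 1-[2-methoxy-3-(3-methylbut-2-en-1-yl)-4-(prop-2-en-1-yloxy)phenyl]ethanone
Product: 10 2-bromo-1-[2-methoxy-3-(3-methylbut-2-en-1-yl)-4-(prop-2-en-1-yloxy)phenyl]ethanone, via silyl enol ether 9 (not isolated)
Conditions: LiN(SiMe3)2, TMSCl, THF, −78 °C; crude enol ether, then NBS, THF, −78 to 0 °C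
Reagents that add atoms: N-bromosuccinimide, O=C1CCC(=O)N1Br; chlorotrimethylsilane, C[Si](C)(C)Cl (silyl group held only in 9)
Why: kinetic enolization and O-silylation followed by electrophilic bromination of the silyl enol ether, which at low temperature should be far more reactive toward NBS than the prenyl and allyl alkenes or the arene.

Step 7
Reactants: 3 2-hydroxy-4-methoxy-6-[(3-methylbut-2-en-1-yl)oxy]benzaldehyde; 10 2-bromo-1-[2-methoxy-3-(3-methylbut-2-en-1-yl)-4-(prop-2-en-1-yloxy)phenyl]ethanone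
Product: 11 4-methoxy-2-{2-[2-methoxy-3-(3-methylbut-2-en-1-yl)-4-(prop-2-en-1-yloxy)phenyl]-2-oxoethoxy}-6-[(3-methylbut-2-en-1-yl)oxy]benzaldehyde
Conditions: K2CO3 (1.2 equiv), acetone, rt
Reagents that add atoms: none
Why: Williamson etherification (SN2 at a reactive phenacyl bromide) by the phenoxide of 3, run with mild base at room temperature so that the product does not go on to a benzofuran by Rap–Stoermer aldol condensation.

Step 8
Reactants: 11 4-methoxy-2-{2-[2-methoxy-3-(3-methylbut-2-en-1-yl)-4-(prop-2-en-1-yloxy)phenyl]-2-oxoethoxy}-6-[(3-methylbut-2-en-1-yl)oxy]benzaldehyde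
Product: 12 (3S)-3-hydroxy-7-methoxy-3-[2-methoxy-3-(3-methylbut-2-en-1-yl)-4-(prop-2-en-1-yloxy)phenyl]-5-[(3-methylbut-2-en-1-yl)oxy]-2,3-dihydro-4H-chromen-4-one
Conditions: (5aS,10bR)-2-[3,5-bis(trifluoromethyl)phenyl]-5a,10b-dihydro-4H,6H-indeno[2,1-b][1,2,4]triazolo[4,3-d][1,4]oxazin-2-ium tetrafluoroborate (10 mol%), Et3N (20 mol%), toluene, rt
Reagents that add atoms: none
Why: Deprotonation of the triazolium salt gives the carbene, which adds to the formyl carbon of 11; proton transfer gives the nucleophilic Breslow enaminol (an acyl anion equivalent at the future C4), which attacks the tethered aryl ketone (the future C3), and collapse of the adduct releases the carbene and the α-ketol. This is the enantioselective intramolecular crossed aldehyde–ketone benzoin reaction, known for 2-(2-oxo-2-arylethoxy)benzaldehydes as a route to 3-hydroxychroman-4-ones. Ring C closes in a 6-exo-trig mode, the carbon nucleophile attacking a ketone carbonyl whose oxygen stays outside the new ring. The C3 stereocenter is under catalyst control: the fused aminoindanol framework blocks one face of the enaminol and a hydrogen bond from the enol hydroxyl to the ketone oxygen fixes the approach, so that the Re face of the ketone should be attacked, which gives the (S) carbinol. The step needs chemoselectivity for carbene addition over base-mediated enolization of the OCH2C(=O) unit (aldol closure to a benzofuran), secured by a weakly basic, electron-poor N-aryl triazolylidene with only a trialkylamine as base, and a fixed assignment of roles, secured because only the aldehyde can form a Breslow intermediate. The prenyl ether on the second ortho oxygen keeps that phenol from quenching the catalyst and is small enough to leave the formyl group accessible.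

Step 9
Reactants: 12 (3S)-3-hydroxy-7-methoxy-3-[2-methoxy-3-(3-methylbut-2-en-1-yl)-4-(prop-2-en-1-yloxy)phenyl]-5-[(3-methylbut-2-en-1-yl)oxy]-2,3-dihydro-4H-chromen-4-one
Product: 15 (3S)-3,5-dihydroxy-7-methoxy-3-[2-methoxy-3-(3-methylbut-2-en-1-yl)-4-(prop-2-en-1-yloxy)phenyl]-8-(3-methylbut-2-en-1-yl)-2,3-dihydro-4H-chromen-4-one, via ortho-dienone 13 (not isolated), via para-dienone 14 (not isolated)
Conditions: Eu(fod)3, i.e. tris(6,6,7,7,8,8,8-heptafluoro-2,2-dimethyloctane-3,5-dionato)europium (10 mol%), NaHCO3, chlorobenzene, 80 °C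
Reagents that add atoms: none
Why: Lewis acid-catalysed domino para-Claisen–Cope rearrangement, in which chelation of europium between the C4 carbonyl and O5 should accelerate the [3,3] shift to C6, a Cope shift then carries the group on to C8 as a normal prenyl unit with relief of crowding, and tautomerization restores ring A with a free 5-OH; C3 is remote and not touched.

Step 10
Reactants: 15 (3S)-3,5-dihydroxy-7-methoxy-3-[2-methoxy-3-(3-methylbut-2-en-1-yl)-4-(prop-2-en-1-yloxy)phenyl]-8-(3-methylbut-2-en-1-yl)-2,3-dihydro-4H-chromen-4-one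
Product: 16 sophonorol F, (3S)-3,5-dihydroxy-3-[4-hydroxy-2-methoxy-3-(3-methylbut-2-en-1-yl)phenyl]-7-methoxy-8-(3-methylbut-2-en-1-yl)-2,3-dihydro-4H-chromen-4-one
Conditions: Pd(PPh3)4 (5 mol%), morpholine (5 equiv), THF, rt
Reagents that add atoms: none
Why: Tsuji–Trost deallylation, in which zerovalent palladium ionizes the aryl allyl ether and morpholine traps the π-allyl complex under neutral conditions, while the C-prenyl groups (no leaving group), the α-ketol and the C3 stereocenter should be inert.

Compound list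
1 | 2,4,6-trihydroxybenzaldehyde | O=Cc1c(O)cc(O)cc1O | starting material
2 | 2,6-dihydroxy-4-methoxybenzaldehyde | COc1cc(O)c(C=O)c(O)c1 | intermediate
3 | 2-hydroxy-4-methoxy-6-[(3-methylbut-2-en-1-yl)oxy]benzaldehyde | COc1cc(O)c(C=O)c(OCC=C(C)C)c1 | intermediate
4 | 1-(2,4-dihydroxyphenyl)ethanone | CC(=O)c1ccc(O)cc1O | starting material
5 | 1-{2-hydroxy-4-[(2-methylbut-3-en-2-yl)oxy]phenyl}ethanone | CC(=O)c1ccc(OC(C)(C)C=C)cc1O | intermediate
6 | 1-[2,4-dihydroxy-3-(3-methylbut-2-en-1-yl)phenyl]ethanone | CC(=O)c1ccc(O)c(CC=C(C)C)c1O | intermediate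
7 | 1-[2-hydroxy-3-(3-methylbut-2-en-1-yl)-4-(prop-2-en-1-yloxy)phenyl]ethanone (not isolated) | CC(=O)c1ccc(OCC=C)c(CC=C(C)C)c1O | intermediate
8 | 1-[2-methoxy-3-(3-methylbut-2-en-1-yl)-4-(prop-2-en-1-yloxy)phenyl]ethanone | CC(=O)c1ccc(OCC=C)c(CC=C(C)C)c1OC | intermediate
9 | {1-[2-methoxy-3-(3-methylbut-2-en-1-yl)-4-(prop-2-en-1-yloxy)phenyl]ethenyloxy}trimethylsilane (not isolated) | C=C(O[Si](C)(C)C)c1ccc(OCC=C)c(CC=C(C)C)c1OC | intermediate
10 | 2-bromo-1-[2-methoxy-3-(3-methylbut-2-en-1-yl)-4-(prop-2-en-1-yloxy)phenyl]ethanone | BrCC(=O)c1ccc(OCC=C)c(CC=C(C)C)c1OC | intermediate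
11 | 4-methoxy-2-{2-[2-methoxy-3-(3-methylbut-2-en-1-yl)-4-(prop-2-en-1-yloxy)phenyl]-2-oxoethoxy}-6-[(3-methylbut-2-en-1-yl)oxy]benzaldehyde | COc1cc(OCC=C(C)C)c(C=O)c(OCC(=O)c2ccc(OCC=C)c(CC=C(C)C)c2OC)c1 | intermediate
12 | (3S)-3-hydroxy-7-methoxy-3-[2-methoxy-3-(3-methylbut-2-en-1-yl)-4-(prop-2-en-1-yloxy)phenyl]-5-[(3-methylbut-2-en-1-yl)oxy]-2,3-dihydro-4H-chromen-4-one | COc1cc(OCC=C(C)C)c2c(c1)OC[C@@](O)(c1ccc(OCC=C)c(CC=C(C)C)c1OC)C2=O | intermediate
13 | (3S)-3-hydroxy-7-methoxy-3-[2-methoxy-3-(3-methylbut-2-en-1-yl)-4-(prop-2-en-1-yloxy)phenyl]-6-(2-methylbut-3-en-2-yl)-2,3-dihydro-4H-chromene-4,5(6H)-dione (not isolated) | COC1=CC2=C(C(=O)C1C(C)(C)C=C)C(=O)[C@](O)(c1ccc(OCC=C)c(CC=C(C)C)c1OC)CO2 | intermediate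
14 | (3S)-3-hydroxy-7-methoxy-3-[2-methoxy-3-(3-methylbut-2-en-1-yl)-4-(prop-2-en-1-yloxy)phenyl]-8-(3-methylbut-2-en-1-yl)-2,3-dihydro-4H-chromene-4,5(8H)-dione (not isolated) | COC1=CC(=O)C2=C(OC[C@@](O)(c3ccc(OCC=C)c(CC=C(C)C)c3OC)C2=O)C1CC=C(C)C | intermediate
15 | (3S)-3,5-dihydroxy-7-methoxy-3-[2-methoxy-3-(3-methylbut-2-en-1-yl)-4-(prop-2-en-1-yloxy)phenyl]-8-(3-methylbut-2-en-1-yl)-2,3-dihydro-4H-chromen-4-one | COc1cc(O)c2c(c1CC=C(C)C)OC[C@@](O)(c1ccc(OCC=C)c(CC=C(C)C)c1OC)C2=O | intermediate
16 | sophonorol F, (3S)-3,5-dihydroxy-3-[4-hydroxy-2-methoxy-3-(3-methylbut-2-en-1-yl)phenyl]-7-methoxy-8-(3-methylbut-2-en-1-yl)-2,3-dihydro-4H-chromen-4-one | COc1cc(O)c2c(c1CC=C(C)C)OC[C@@](O)(c1ccc(O)c(CC=C(C)C)c1OC)C2=O | target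

Total step count: 10. Longest linear sequence: 8 steps (steps 3 to 10, from 4).

Steps most likely to fail

Step 8. The carbene may add only sluggishly to the electron-rich formyl group flanked by two ortho alkoxy groups, so that enolization and aldol closure to a benzofuran take over; the facial selectivity at the ketone may also be insufficient. The fallback sets out from 11 and comes back at 15 by reversing the order of ring closure and prenyl relay. Compound 11 is first submitted to the Claisen–Cope conditions of step 9 (Eu(fod)3, NaHCO3, chlorobenzene, 80 °C) to give 6-hydroxy-4-methoxy-2-{2-[2-methoxy-3-(3-methylbut-2-en-1-yl)-4-(prop-2-en-1-yloxy)phenyl]-2-oxoethoxy}-3-(3-methylbut-2-en-1-yl)benzaldehyde F1. Its aldehyde is now a hydrogen-bonded salicylaldehyde with one small ortho substituent, and the internal hydrogen bond should activate the carbonyl toward the carbene. Benzoin cyclization of F1 with the same triazolium salt and Et3N in toluene would then give 15 directly.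

Step 9. The domino may stop after the first shift, the ortho-dienone tautomerizing to the 6-(2-methylbut-3-en-2-yl) phenol, or the Lewis acid may cause loss of the prenyl group from oxygen. The fallback places the C8 prenyl group before ring closure by an ortho-Claisen shift from the future O1; it sets out from 2 and comes back at 16. Mono-O-allylation of 2 with tert-butyl 2-methylbut-3-en-2-yl carbonate and Pd(PPh3)4 in THF at 0 °C would give 2-hydroxy-4-methoxy-6-[(2-methylbut-3-en-2-yl)oxy]benzaldehyde F2. Allyl bromide and K2CO3 in DMF would convert it into 4-methoxy-2-[(2-methylbut-3-en-2-yl)oxy]-6-(prop-2-en-1-yloxy)benzaldehyde F3. Heating in toluene at 110 °C should move the tertiary allyl group to the only free ortho carbon and give 2-hydroxy-4-methoxy-3-(3-methylbut-2-en-1-yl)-6-(prop-2-en-1-yloxy)benzaldehyde F4, whose free hydroxyl lies next to the prenyl group. Alkylation of F4 with 10 (K2CO3, acetone, rt) would give 4-methoxy-2-{2-[2-methoxy-3-(3-methylbut-2-en-1-yl)-4-(prop-2-en-1-yloxy)phenyl]-2-oxoethoxy}-3-(3-methylbut-2-en-1-yl)-6-(prop-2-en-1-yloxy)benzaldehyde F5. The benzoin cyclization under the conditions of step 8 would give (3S)-3-hydroxy-7-methoxy-3-[2-methoxy-3-(3-methylbut-2-en-1-yl)-4-(prop-2-en-1-yloxy)phenyl]-8-(3-methylbut-2-en-1-yl)-5-(prop-2-en-1-yloxy)-2,3-dihydro-4H-chromen-4-one F6. Removal of both allyl ethers with Pd(PPh3)4 and morpholine would give 16.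

Step 7. Under carbonate base the chelated, flanked phenol may alkylate slowly while the product enolizes and cyclizes onto its own aldehyde (Rap–Stoermer condensation). The fallback forms the same ether under neutral redox-condensation conditions; it sets out from 10 and 3 and comes back at 11. Displacement of bromide from 10 with HCO2K in methanol at 60 °C would give 2-[2-methoxy-3-(3-methylbut-2-en-1-yl)-4-(prop-2-en-1-yloxy)phenyl]-2-oxoethyl formate F7, which is methanolysed in the same flask to 2-hydroxy-1-[2-methoxy-3-(3-methylbut-2-en-1-yl)-4-(prop-2-en-1-yloxy)phenyl]ethanone F8. Mitsunobu etherification of F8 with the acidic phenol 3 (PPh3, diisopropyl azodicarboxylate, THF, 0 °C) would give 11.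

Further compounds
F1 | step 8 | 6-hydroxy-4-methoxy-2-{2-[2-methoxy-3-(3-methylbut-2-en-1-yl)-4-(prop-2-en-1-yloxy)phenyl]-2-oxoethoxy}-3-(3-methylbut-2-en-1-yl)benzaldehyde | COc1cc(O)c(C=O)c(OCC(=O)c2ccc(OCC=C)c(CC=C(C)C)c2OC)c1CC=C(C)C
F2 | step 9 | 2-hydroxy-4-methoxy-6-[(2-methylbut-3-en-2-yl)oxy]benzaldehyde | COc1cc(O)c(C=O)c(OC(C)(C)C=C)c1
F3 | step 9 | 4-methoxy-2-[(2-methylbut-3-en-2-yl)oxy]-6-(prop-2-en-1-yloxy)benzaldehyde | COc1cc(OCC=C)c(C=O)c(OC(C)(C)C=C)c1
F4 | step 9 | 2-hydroxy-4-methoxy-3-(3-methylbut-2-en-1-yl)-6-(prop-2-en-1-yloxy)benzaldehyde | COc1cc(OCC=C)c(C=O)c(O)c1CC=C(C)C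
F5 | step 9 | 4-methoxy-2-{2-[2-methoxy-3-(3-methylbut-2-en-1-yl)-4-(prop-2-en-1-yloxy)phenyl]-2-oxoethoxy}-3-(3-methylbut-2-en-1-yl)-6-(prop-2-en-1-yloxy)benzaldehyde | COc1cc(OCC=C)c(C=O)c(OCC(=O)c2ccc(OCC=C)c(CC=C(C)C)c2OC)c1CC=C(C)C
F6 | step 9 | (3S)-3-hydroxy-7-methoxy-3-[2-methoxy-3-(3-methylbut-2-en-1-yl)-4-(prop-2-en-1-yloxy)phenyl]-8-(3-methylbut-2-en-1-yl)-5-(prop-2-en-1-yloxy)-2,3-dihydro-4H-chromen-4-one | COc1cc(OCC=C)c2c(c1CC=C(C)C)OC[C@@](O)(c1ccc(OCC=C)c(CC=C(C)C)c1OC)C2=O
F7 | step 7 | 2-[2-methoxy-3-(3-methylbut-2-en-1-yl)-4-(prop-2-en-1-yloxy)phenyl]-2-oxoethyl formate | O=COCC(=O)c1ccc(OCC=C)c(CC=C(C)C)c1OC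
F8 | step 7 | 2-hydroxy-1-[2-methoxy-3-(3-methylbut-2-en-1-yl)-4-(prop-2-en-1-yloxy)phenyl]ethanone | OCC(=O)c1ccc(OCC=C)c(CC=C(C)C)c1OC
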